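**Retrosynthetic overview**
1. The C7=C8 enoic acid of ring B is an aldol–dehydration retron: target 21 ⇒ unmasking of two tert-butyl esters and the C13 dioxolane ⇒ E1cB dehydration ⇒ 7-hydroxy-8-carboxylate trans-decalin 18.
2. Ring B of 18 is cut at C9–C10 and C7–C8. C10 (quaternary, methyl-bearing) and C9 (β to the C8 carboxyl) are both electrophilic in polar terms, so they are joined through a C10 radical made by hydrogen-atom transfer to the C1=C10 alkene of ring A aldehyde 11; the C8 enolate then closes on the C7 aldehyde.
3. Ring A aldehyde 11 ⇒ Claisen rearrangement of the vinyl ether of allylic alcohol 8 (C1–O to C5–C6 chirality transfer, alkene moves to C1=C10) ⇒ CBS reduction of enone 7 ⇒ Saegusa oxidation of an asymmetric Diels–Alder adduct of methacrolein that sets the C4 quaternary centre.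
4. Enoate 17 ⇒ cross-metathesis of a ketal-protected 2-methylhept-6-en-3-one with tert-butyl acrylate.
5. Ring order: ring A by Diels–Alder reaction, then ring B by the radical–polar annulation; ring C is never closed.

Key step: step 11

Remark on numbering: abietane numbering is used for the carbons of the target (C4 quaternary carboxyl carbon, C5/C10 ring fusion, C9 chain-bearing CH, C7=C8 alkene, C13 ketone, C14 and C18 carboxyl carbons).
Assumption: the sense of induction in step 2 is assigned from the accepted model for 2-substituted acroleins with the (R)-oxazaborolidinium catalyst; the (S)-catalyst is equally available and would be used if the adduct proved to be the enantiomer of 4.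

**Route**

Step 1
Reactants: 1 3-methylbut-3-en-2-one
Product: 2 triisopropyl[(3-methylbuta-1,3-dien-2-yl)oxy]silane
Conditions: TIPSOTf, Et3N, Et2O, 0 °C → rt
Reagents that add atoms: triisopropylsilyl trifluoromethanesulfonate, CC(C)[Si](OS(=O)(=O)C(F)(F)F)(C(C)C)C(C)C
Why: Soft enolisation and O-silylation (silyl enol ether formation) should give the 2-siloxy diene cleanly because the acetyl methyl is the only enolisable position.

Step 2
Reactants: 2 triisopropyl[(3-methylbuta-1,3-dien-2-yl)oxy]silane; 3 methacrolein
Product: 4 (R)-1,3-dimethyl-4-[(triisopropylsilyl)oxy]cyclohex-3-ene-1-carbaldehyde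
Conditions: oxazaborolidine from (R)-α,α-diphenylprolinol and o-tolylboroxine, activated with HNTf2 (10 mol %), CH2Cl2, −78 °C
Reagents that add atoms: none
Why: Cationic oxazaborolidine-catalysed asymmetric Diels–Alder reaction, in which the siloxy group directs the "para" orientation (enol ether at C1=C10, C4 bonded to C5H2 and C3H2) and the catalyst shields one face of the s-trans enal and so sets the C4 quaternary centre.

Step 3
Reactants: 4 (R)-1,3-dimethyl-4-[(triisopropylsilyl)oxy]cyclohex-3-ene-1-carbaldehyde
Product: 5 (R)-1,3-dimethyl-4-oxocyclohex-2-ene-1-carbaldehyde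
Conditions: Pd(OAc)2 (10 mol %), O2 (1 atm), DMSO, 60 °C
Reagents that add atoms: none
Why: Saegusa–Ito oxidation, in which the palladium enolate at C10 should undergo β-hydride elimination into the ring (C5–H) to give the conjugated endocyclic enone, leaving the non-enolisable C4 centre untouched.

Step 4
Reactants: 5 (R)-1,3-dimethyl-4-oxocyclohex-2-ene-1-carbaldehyde
Product: 6 (R)-1,3-dimethyl-4-oxocyclohex-2-ene-1-carboxylic acid
Conditions: NaClO2, NaH2PO4, 2-methylbut-2-ene, t-BuOH/H2O, 0 °C → rt
Reagents that add atoms: sodium chlorite, [Na+].[O-]Cl=O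
Why: Pinnick oxidation converts the α-quaternary aldehyde to the acid under mildly acidic conditions that the enone tolerates; the acid is used without heating.

Step 5
Reactants: 6 (R)-1,3-dimethyl-4-oxocyclohex-2-ene-1-carboxylic acid
Product: 7 tert-butyl (R)-1,3-dimethyl-4-oxocyclohex-2-ene-1-carboxylate
Conditions: tert-butyl 2,2,2-trichloroacetimidate, BF3·OEt2 (cat.), CH2Cl2/cyclohexane, rt
Reagents that add atoms: tert-butyl 2,2,2-trichloroacetimidate, CC(C)(C)OC(=N)C(Cl)(Cl)Cl
Why: Esterification by O-alkylation of the carboxylate with the tert-butyl cation equivalent needs no attack at the hindered acyl carbon.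

Step 6
Reactants: 7 tert-butyl (R)-1,3-dimethyl-4-oxocyclohex-2-ene-1-carboxylate
Product: 8 tert-butyl (1R,4R)-4-hydroxy-1,3-dimethylcyclohex-2-ene-1-carboxylate
Conditions: (S)-2-methyl-CBS-oxazaborolidine (15 mol %), BH3·SMe2, THF, −20 °C
Reagents that add atoms: none
Why: Corey–Bakshi–Shibata reduction, in which the α-methyl vinyl carbon acts as the large group so that the (S)-catalyst should deliver hydride to give the (R)-carbinol at C1, cis to the C4 methyl, under reagent control.

Step 7
Reactants: 8 tert-butyl (1R,4R)-4-hydroxy-1,3-dimethylcyclohex-2-ene-1-carboxylate; 9 ethyl vinyl ether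
Product: 11 tert-butyl (1R,2R)-1,3-dimethyl-2-(2-oxoethyl)cyclohex-3-ene-1-carboxylate, via allyl vinyl ether 10 (not isolated)
Conditions: Hg(OAc)2 (20 mol %), 9 as solvent, reflux; filtration through basic alumina; then decane, 180 °C, sealed tube
Reagents that add atoms: none
Why: Mercury-catalysed vinyl exchange followed by Claisen rearrangement, whose suprafacial [3,3] shift forms C5–C6 on the face that carried the C1 oxygen (cis to the C4 methyl, anti to the pseudoaxial ester), sets C5, moves the alkene to C1=C10 and releases the C7 aldehyde.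

Step 8
Reactants: 12 N-methoxy-N,2-dimethylpropanamide; 13 but-3-en-1-ylmagnesium bromide
Product: 14 2-methylhept-6-en-3-one
Conditions: THF, 0 °C → rt; then 1 M HCl
Reagents that add atoms: none
Why: Weinreb ketone synthesis, in which the chelated tetrahedral intermediate prevents over-addition.

Step 9
Reactants: 14 2-methylhept-6-en-3-one
Product: 15 2-(but-3-en-1-yl)-2-(propan-2-yl)-1,3-dioxolane
Conditions: ethylene glycol, p-TsOH·H2O (cat.), benzene, reflux, Dean–Stark
Reagents that add atoms: ethylene glycol, OCCO
Why: Acid-catalysed ketalisation with azeotropic removal of water masks the C13 ketone, which would otherwise compete with the C7 aldehyde for the C8 enolate in step 11.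

Step 10
Reactants: 15 2-(but-3-en-1-yl)-2-(propan-2-yl)-1,3-dioxolane; 16 tert-butyl acrylate
Product: 17 tert-butyl (E)-5-[2-(propan-2-yl)-1,3-dioxolan-2-yl]pent-2-enoate
Conditions: second-generation Hoveyda–Grubbs catalyst (3 mol %), 16 (3 equiv), CH2Cl2, 40 °C
Reagents that add atoms: none
Why: Olefin cross-metathesis of a terminal alkene with an acrylate is selective for the cross product and for the E enoate.

Step 11
Reactants: 11 tert-butyl (1R,2R)-1,3-dimethyl-2-(2-oxoethyl)cyclohex-3-ene-1-carboxylate; 17 tert-butyl (E)-5-[2-(propan-2-yl)-1,3-dioxolan-2-yl]pent-2-enoate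
Product: 18 di-tert-butyl 13,13-ethylenedioxy-7β-hydroxy-13,14-seco-abietane-14,18-dioate (5α-H/8β-H/9α-H/10β-methyl)
Conditions: Fe(acac)3 (30 mol %), PhSiH3 (slow addition), 17 (3 equiv), EtOH/ethylene glycol, 0 °C → rt
Reagents that add atoms: none
Why: The iron hydride formed from Fe(acac)3 and PhSiH3 transfers a hydrogen atom to C1 of the electron-rich trisubstituted alkene (Markovnikov, the electron-poor enoate being left alone), the nucleophilic tertiary C10 radical adds to the β-carbon C9 of 17, and the α-ester radical is reduced by divalent iron to the trivalent iron enolate, which adds to the C7 aldehyde; the closest known reaction type is the metal-hydride hydrogen-atom-transfer Giese addition with aldol termination used to annulate γ,δ-unsaturated aldehydes with Michael acceptors. Ring B closes by a 6-(enolexo)-exo-trig aldol addition, the C9–C10 bond itself being made intermolecularly. C10 is controlled by ring A: the β face is blocked by the 1,3-related axial C4 methyl, so the new bond forms equatorially from the α face, trans to the C5 side arm, which gives the trans ring fusion. C9 is controlled by the staggered approach to this radical, in which H9 lies under ring A, the C11 chain takes the open sector beside C1 and the enoate carbon C8, tilted away by the obtuse attack angle, takes the sector beside the C5 arm, which should favour the 9α-H epimer. C8 and C7 arise in a chair-like aldol transition state (ester and hydroxyl equatorial under the reversible conditions) and are of no consequence because both are removed in step 12. The step needs cross-addition to outrun reduction of the C10 radical and aldol closure to outrun protonation of the enolate, which the excess of 17 and the six-membered chair that places the aldehyde next to the enolate are expected to secure.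

Step 12
Reactants: 18 di-tert-butyl 13,13-ethylenedioxy-7β-hydroxy-13,14-seco-abietane-14,18-dioate
Product: 20 di-tert-butyl 13,13-ethylenedioxy-13,14-seco-abiet-7-ene-14,18-dioate, via C7 mesylate 19 (not isolated)
Conditions: MsCl, Et3N, CH2Cl2, 0 °C; then DBU, 40 °C
Reagents that add atoms: methanesulfonyl chloride, CS(=O)(=O)Cl (its atoms are retained in 19 only)
Why: Mesylation followed by E1cB elimination through the C8 ester enolate can only give the conjugated C7=C8 enoate, and every C7/C8 diastereomer of 18 converges on it; C9 is not acidic and is not touched.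

Step 13
Reactants: 20 di-tert-butyl 13,13-ethylenedioxy-13,14-seco-abiet-7-ene-14,18-dioate
Product: 21 (1R,4aS,5R,8aR)-1,4a-dimethyl-5-(4-methyl-3-oxopentyl)-1,2,3,4,4a,5,8,8a-octahydronaphthalene-1,6-dicarboxylic acid (CNP0333046.1)
Conditions: TFA/CH2Cl2/H2O (10:10:1), rt
Reagents that add atoms: water, O
Why: Acidolysis cleaves both tert-butyl esters by the alkyl–oxygen (tert-butyl cation) pathway, which is indifferent to the hindrance at C4, and hydrolyses the dioxolane in the same operation without base, so the enoic acid and all four stereocentres are untouched.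

**Compound list**
1 | 3-methylbut-3-en-2-one | CC(=O)C(C)=C | starting material
2 | triisopropyl[(3-methylbuta-1,3-dien-2-yl)oxy]silane | C=C(C)C(=C)O[Si](C(C)C)(C(C)C)C(C)C | intermediate
3 | methacrolein (2-methylprop-2-enal) | CC(=C)C=O | starting material
4 | (R)-1,3-dimethyl-4-[(triisopropylsilyl)oxy]cyclohex-3-ene-1-carbaldehyde | O=C[C@@]1(C)CC(C)=C(O[Si](C(C)C)(C(C)C)C(C)C)CC1 | intermediate
5 | (R)-1,3-dimethyl-4-oxocyclohex-2-ene-1-carbaldehyde | O=C[C@@]1(C)C=C(C)C(=O)CC1 | intermediate
6 | (R)-1,3-dimethyl-4-oxocyclohex-2-ene-1-carboxylic acid | OC(=O)[C@@]1(C)C=C(C)C(=O)CC1 | intermediate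
7 | tert-butyl (R)-1,3-dimethyl-4-oxocyclohex-2-ene-1-carboxylate | CC(C)(C)OC(=O)[C@@]1(C)C=C(C)C(=O)CC1 | intermediate
8 | tert-butyl (1R,4R)-4-hydroxy-1,3-dimethylcyclohex-2-ene-1-carboxylate | O[C@@H]1CC[C@@](C)(C(=O)OC(C)(C)C)C=C1C | intermediate
9 | ethyl vinyl ether | C=COCC | starting material
10 | tert-butyl (1R,4R)-4-(ethenyloxy)-1,3-dimethylcyclohex-2-ene-1-carboxylate | C=CO[C@@H]1CC[C@@](C)(C(=O)OC(C)(C)C)C=C1C | intermediate
11 | tert-butyl (1R,2R)-1,3-dimethyl-2-(2-oxoethyl)cyclohex-3-ene-1-carboxylate | O=CC[C@@H]1C(C)=CCC[C@@]1(C)C(=O)OC(C)(C)C | intermediate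
12 | N-methoxy-N,2-dimethylpropanamide | CC(C)C(=O)N(C)OC | starting material
13 | but-3-en-1-ylmagnesium bromide | C=CCC[Mg]Br | starting material
14 | 2-methylhept-6-en-3-one | CC(C)C(=O)CCC=C | intermediate
15 | 2-(but-3-en-1-yl)-2-(propan-2-yl)-1,3-dioxolane | CC(C)C1(CCC=C)OCCO1 | intermediate
16 | tert-butyl acrylate | C=CC(=O)OC(C)(C)C | starting material
17 | tert-butyl (E)-5-[2-(propan-2-yl)-1,3-dioxolan-2-yl]pent-2-enoate | CC(C)C1(OCCO1)CC/C=C/C(=O)OC(C)(C)C | intermediate
18 | di-tert-butyl 13,13-ethylenedioxy-7β-hydroxy-13,14-seco-abietane-14,18-dioate (4α-ester, 5α-H, 8β-H, 9α-H, 10β-methyl) | CC(C)C1(OCCO1)CC[C@H]2[C@H](C(=O)OC(C)(C)C)[C@@H](O)C[C@@H]3[C@]2(C)CCC[C@@]3(C)C(=O)OC(C)(C)C | intermediate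
19 | C7 methanesulfonate of 18 | CC(C)C1(OCCO1)CC[C@H]2[C@H](C(=O)OC(C)(C)C)[C@@H](OS(C)(=O)=O)C[C@@H]3[C@]2(C)CCC[C@@]3(C)C(=O)OC(C)(C)C | intermediate
20 | di-tert-butyl 13,13-ethylenedioxy-13,14-seco-abiet-7-ene-14,18-dioate | CC(C)C1(OCCO1)CC[C@H]2C(C(=O)OC(C)(C)C)=CC[C@@H]3[C@]2(C)CCC[C@@]3(C)C(=O)OC(C)(C)C | intermediate
21 | (1R,4aS,5R,8aR)-1,4a-dimethyl-5-(4-methyl-3-oxopentyl)-1,2,3,4,4a,5,8,8a-octahydronaphthalene-1,6-dicarboxylic acid | CC(C)C(=O)CC[C@H]1C(C(=O)O)=CC[C@@H]2[C@]1(C)CCC[C@@]2(C)C(=O)O | target

**Step count**
Total: 13 steps. Longest linear sequence: 10 steps (steps 1–7 and 11–13); steps 8–10 form the three-step side branch to 17.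

**Steps most likely to fail**

Step 11. Three processes may defeat it: reduction of the C10 radical before it finds the β-alkyl enoate, poor facial selectivity at C9 in the intermolecular addition, and protonation of the ester enolate before aldol closure. The fallback reverses the order of bond formation so that the radical step becomes a ring closure. It sets out from 17 and 11. Conjugate reduction–selenenylation of 17 (Li(s-Bu)3BH, then PhSeCl) should give tert-butyl 5-[2-(propan-2-yl)-1,3-dioxolan-2-yl]-2-(phenylselanyl)pentanoate F1. Its lithium enolate (LDA, THF, −78 °C) adds to aldehyde 11 to give the α-selanyl β-hydroxy ester F2, which makes the C7–C8 bond by an ordinary aldol addition. Oxidation with H2O2/pyridine and selenoxide syn-elimination away from the carbinol give the α-alkylidene β-hydroxy ester F3 with a C8=C9 alkene. Fe(acac)3/PhSiH3 then generates the C10 radical, which closes ring B by 6-endo-trig conjugate addition onto C9 through a chair that places the C11 chain equatorial. Protonation at C8 brings the sequence back to the route at 18, as C7/C8 epimers that all converge in step 12.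

Step 7. The sigmatropic shift must form a bond next to the C4 quaternary carbon, and at the temperature this needs the vinyl ether may lose acetaldehyde or the tert-butyl ester may lose isobutene. The fallback is an enolate Claisen rearrangement at low temperature and sets out from 8. Acetylation (Ac2O, DMAP, pyridine) gives the allylic acetate F4. Ireland–Claisen rearrangement (LDA, TMSCl, THF, −78 → 60 °C, aqueous work-up) gives the acid 2-[(1R,6R)-6-(tert-butoxycarbonyl)-2,6-dimethylcyclohex-2-en-1-yl]acetic acid F5 with the same suprafacial chirality transfer. Reduction through the mixed anhydride (i-BuOCOCl, N-methylmorpholine; NaBH4) gives the primary alcohol F6, and Dess–Martin oxidation returns to the route at 11.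

Step 3. Transfer of the bulky silyl enol ether to palladium may be slow, and β-hydride elimination may go toward the methyl group and give the exocyclic enone. The fallback is a halogenation–dehydrohalogenation and sets out from 4. NBS in THF at 0 °C gives the tertiary α-bromo ketone (1R)-3-bromo-1,3-dimethyl-4-oxocyclohexane-1-carbaldehyde F7. Li2CO3/LiBr in DMF at 120 °C then eliminates HBr to the thermodynamically preferred endocyclic enone, returning to the route at 5.

**Further compounds**
F1 | step 11 | tert-butyl 5-[2-(propan-2-yl)-1,3-dioxolan-2-yl]-2-(phenylselanyl)pentanoate | CC(C)C1(OCCO1)CCCC([Se]c1ccccc1)C(=O)OC(C)(C)C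
F2 | step 11 | α-selanyl β-hydroxy ester from F1 and 11 (C7 and C8 as a mixture) | CC(C)C1(OCCO1)CCCC([Se]c1ccccc1)(C(=O)OC(C)(C)C)C(O)C[C@@H]1C(C)=CCC[C@@]1(C)C(=O)OC(C)(C)C
F3 | step 11 | α-alkylidene β-hydroxy ester with the C8=C9 alkene (C7 and alkene geometry as a mixture) | CC(C)C1(OCCO1)CCC=C(C(=O)OC(C)(C)C)C(O)C[C@@H]1C(C)=CCC[C@@]1(C)C(=O)OC(C)(C)C
F4 | step 7 | tert-butyl (1R,4R)-4-acetoxy-1,3-dimethylcyclohex-2-ene-1-carboxylate | CC(=O)O[C@@H]1CC[C@@](C)(C(=O)OC(C)(C)C)C=C1C
F5 | step 7 | 2-[(1R,6R)-6-(tert-butoxycarbonyl)-2,6-dimethylcyclohex-2-en-1-yl]acetic acid | OC(=O)C[C@@H]1C(C)=CCC[C@@]1(C)C(=O)OC(C)(C)C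
F6 | step 7 | tert-butyl (1R,2R)-2-(2-hydroxyethyl)-1,3-dimethylcyclohex-3-ene-1-carboxylate | OCC[C@@H]1C(C)=CCC[C@@]1(C)C(=O)OC(C)(C)C
F7 | step 3 | (1R)-3-bromo-1,3-dimethyl-4-oxocyclohexane-1-carbaldehyde (C3 as a mixture) | O=C[C@@]1(C)CC(C)(Br)C(=O)CC1
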